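**Plan**

- Numbering used in the text (target): ring C1 = C(OH)CH3, C2 = C=O, C3 = CH–OAng, C4 = CH carrying the side chain, C5 = CH–OAng, C6 = CH–OH; side chain C7(=CH2)–C8(OAng)–C9H2–C10/C11 epoxide. Compound names use their own locants.
- Retrosynthesis: the three angelates and the side-chain epoxide are removed first (C–O), then C7–C8 (vinyl iodide + aldehyde), then the ring bonds C1–C2 and C4–C5 are cut together.
- Enabling feature: in the cyclohexane ring, C6 is a latent ketone flanked by its two α-carbons C5 and C1 (C1 bearing the methyl group), and C2–C3–C4 is a latent enal (C2 aldehyde carbon, C4 β-carbon). The ring is therefore a latent 2-methylcyclohex-2-enone, open to a one-flask Michael/aldol condensation [3+3] annulation.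
- Forward: enynal + tert-butyl 3-oxopentanoate give the enone; the alkyne becomes the 2-iodoalkene; α′-hydroxylation at C5; Wharton transposition of the carbonyl from C6 to C2; α′-hydroxylation at C3; epoxidation and trans-diaxial hydrolysis for C6/C1; Nozaki–Hiyama–Kishi coupling; desilylation; triple angeloylation; epoxidation.
- Stereochemistry: C4 from the amine catalyst; C5 and C3 by enolate hydroxylation trans to the C4 substituent; C1 and C6 by epoxidation anti to the C5 silyloxy group followed by inversion at C6; C8 from the chiral chromium ligand; C10 from the chiral ketone catalyst; Z esters from angelic acid.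

Key step: step 2

Remark: the sense of induction of the (S)-diarylprolinol silyl ether (step 2) and of the chromium ligand (step 14) is assigned from the usual shielding models; if either proves opposite, the enantiomeric catalyst or ligand is used.

**Route**

Step 1
Reactants: 1 3-(trimethylsilyl)prop-2-ynal; 2 (triphenylphosphoranylidene)acetaldehyde
Product: 3 (2E)-5-(trimethylsilyl)pent-2-en-4-ynal
Conditions: toluene, rt (2 as limiting reagent)
Reagents that add atoms: none
Why: Wittig olefination with the stabilised formyl ylide should be E-selective and stop at the mono-adduct because the product enal is less electrophilic than the ynal.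

Step 2
Reactants: 3 (2E)-5-(trimethylsilyl)pent-2-en-4-ynal; 4 tert-butyl 3-oxopentanoate
Product: 6 (5R)-2-methyl-5-[(trimethylsilyl)ethynyl]cyclohex-2-en-1-one, via Michael adduct 5 (not isolated)
Conditions: (S)-2-{bis[3,5-bis(trifluoromethyl)phenyl](trimethylsilyloxy)methyl}pyrrolidine (10 mol %), PhCO2H (10 mol %), toluene, rt; then TsOH·H2O (20 mol %), 80 °C
Reagents that add atoms: none
Why: The amine condenses with 3 to an (E)-iminium ion whose β-carbon (future C4) is attacked by the enol of 4 through its doubly activated carbon (future C5), giving 5 after hydrolysis; under TsOH the tert-butyl ester is cleaved and decarboxylates, the ethyl-ketone α′-carbon (future C1) adds to the aldehyde carbon (future C2) and water is lost, so that C4–C5 and C1–C2 arise in one flask. The closest known reaction type is the amine-catalysed Michael addition/intramolecular aldol condensation of β-keto esters with enals to 5-substituted cyclohex-2-enones (a Robinson-type [3+3] annulation). The ring closes in a 6-(enolexo)-exo-trig aldol, the only closure of 5 that does not give a four-membered ring. The single new stereocentre (C4) is controlled by the catalyst, whose diaryl(silyloxy)methyl group shields one face of the s-trans iminium ion and should lead to the (5R)-enone. The step needs 1,4- over 1,6-addition, secured by the silyl cap on the alkyne terminus, and Michael attack through C5 and not C1 of the keto ester, secured by the ester group, which is then lost.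

Step 3
Reactants: 6 (5R)-2-methyl-5-[(trimethylsilyl)ethynyl]cyclohex-2-en-1-one
Product: 8 (5R)-5-(1-iodoethenyl)-2-methylcyclohex-2-en-1-one, via terminal alkyne 7 (not isolated)
Conditions: K2CO3 (cat.), MeOH, 0 °C; extractive work-up; then NaI, Me3SiCl, H2O, MeCN, 0 °C to rt; NaHCO3/Na2S2O3 work-up
Reagents that add atoms: sodium iodide, [Na+].[I-]
Why: Methanolysis of the C(sp)–Si bond followed by Markovnikov hydroiodination of the terminal alkyne with HI made in the flask should give the 2-iodoalkene at a stage with no acid-labile group, any β-iodo ketone reverting to the enone on basic work-up.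

Step 4
Reactants: 8 (5R)-5-(1-iodoethenyl)-2-methylcyclohex-2-en-1-one
Product: 9 (5R,6S)-6-hydroxy-5-(1-iodoethenyl)-2-methylcyclohex-2-en-1-one
Conditions: KN(SiMe3)2, THF, −78 °C; 2-(phenylsulfonyl)-3-phenyloxaziridine, −78 °C; AcOH quench
Reagents that add atoms: 2-(phenylsulfonyl)-3-phenyloxaziridine, O=S(=O)(c1ccccc1)N1OC1c1ccccc1
Why: Kinetic α′-deprotonation of the enone and Davis oxidation of the cross-conjugated enolate should place the hydroxyl at C5 trans to the adjacent C4 substituent (oxidant approaches anti to it; the trans ketol is also the thermodynamic epimer).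

Step 5
Reactants: 9 (5R,6S)-6-hydroxy-5-(1-iodoethenyl)-2-methylcyclohex-2-en-1-one
Product: 10 (5R,6S)-6-[(tert-butyldimethylsilyl)oxy]-5-(1-iodoethenyl)-2-methylcyclohex-2-en-1-one
Conditions: TBSCl, imidazole, DMF, rt
Reagents that add atoms: tert-butyldimethylsilyl chloride, CC(C)(C)[Si](C)(C)Cl
Why: Standard silylation of the secondary ketol hydroxyl protects C5–OH against the oxidation in step 8 and the basic steps that follow.

Step 6
Reactants: 10 (5R,6S)-6-[(tert-butyldimethylsilyl)oxy]-5-(1-iodoethenyl)-2-methylcyclohex-2-en-1-one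
Product: 11 (1R,3S,4R,6R)-3-[(tert-butyldimethylsilyl)oxy]-4-(1-iodoethenyl)-1-methyl-7-oxabicyclo[4.1.0]heptan-2-one
Conditions: H2O2 (30 % aq.), NaOH (cat.), MeOH, 0 °C
Reagents that add atoms: hydrogen peroxide, OO
Why: Weitz–Scheffer nucleophilic epoxidation touches only the enone double bond; hydroperoxide should add anti to the C4 substituent as in carvone, but the epoxide configuration is erased in step 7.

Step 7
Reactants: 11 (1R,3S,4R,6R)-3-[(tert-butyldimethylsilyl)oxy]-4-(1-iodoethenyl)-1-methyl-7-oxabicyclo[4.1.0]heptan-2-one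
Product: 12 (1R,4R,5R)-4-[(tert-butyldimethylsilyl)oxy]-5-(1-iodoethenyl)-2-methylcyclohex-2-en-1-ol
Conditions: N2H4·H2O, AcOH (cat.), MeOH, 0 °C to rt
Reagents that add atoms: none
Why: Wharton transposition: the epoxy hydrazone fragments with loss of N2 to the allylic alcohol, moving the oxygen from C6 to C2 and the double bond to C6=C1 (the carbinol configuration is immaterial).

Step 8
Reactants: 12 (1R,4R,5R)-4-[(tert-butyldimethylsilyl)oxy]-5-(1-iodoethenyl)-2-methylcyclohex-2-en-1-ol
Product: 13 (4R,5R)-4-[(tert-butyldimethylsilyl)oxy]-5-(1-iodoethenyl)-2-methylcyclohex-2-en-1-one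
Conditions: DMP (1,1,1-triacetoxy-1,1-dihydro-1,2-benziodoxol-3(1H)-one), CH2Cl2, 0 °C to rt
Reagents that add atoms: none
Why: Periodinane oxidation of the allylic alcohol should give the transposed enone (carbonyl now at C2) without touching the vinyl iodide or the silyl ether.

Step 9
Reactants: 13 (4R,5R)-4-[(tert-butyldimethylsilyl)oxy]-5-(1-iodoethenyl)-2-methylcyclohex-2-en-1-one
Product: 14 (4R,5R,6R)-4-[(tert-butyldimethylsilyl)oxy]-6-hydroxy-5-(1-iodoethenyl)-2-methylcyclohex-2-en-1-one
Conditions: KN(SiMe3)2, THF, −78 °C; 2-(phenylsulfonyl)-3-phenyloxaziridine, −78 °C; AcOH quench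
Reagents that add atoms: 2-(phenylsulfonyl)-3-phenyloxaziridine, O=S(=O)(c1ccccc1)N1OC1c1ccccc1
Why: Second Davis oxidation, now of the kinetic C3 enolate of the transposed enone; attack anti to the C4 substituent should give the 3,4-trans ketol (also the thermodynamic epimer).

Step 10
Reactants: 14 (4R,5R,6R)-4-[(tert-butyldimethylsilyl)oxy]-6-hydroxy-5-(1-iodoethenyl)-2-methylcyclohex-2-en-1-one
Product: 15 (4R,5S,6R)-4,6-bis[(tert-butyldimethylsilyl)oxy]-5-(1-iodoethenyl)-2-methylcyclohex-2-en-1-one
Conditions: TBSCl, imidazole, DMF, rt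
Reagents that add atoms: tert-butyldimethylsilyl chloride, CC(C)(C)[Si](C)(C)Cl
Why: Silylation protects the α-ketol against cleavage by alkaline peroxide in step 11.

Step 11
Reactants: 15 (4R,5S,6R)-4,6-bis[(tert-butyldimethylsilyl)oxy]-5-(1-iodoethenyl)-2-methylcyclohex-2-en-1-one
Product: 16 (1R,3R,4S,5S,6R)-3,5-bis[(tert-butyldimethylsilyl)oxy]-4-(1-iodoethenyl)-1-methyl-7-oxabicyclo[4.1.0]heptan-2-one
Conditions: H2O2 (30 % aq.), NaOH (cat.), MeOH, 0 °C
Reagents that add atoms: hydrogen peroxide, OO
Why: Weitz–Scheffer epoxidation in which hydroperoxide should add to C6 anti to the adjacent C5 silyloxy group (the usual 3,4-trans addition to 4-substituted cyclohexenones), placing the epoxide oxygen on the face of the C4 side chain and so fixing the C1 carbinol configuration.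

Step 12
Reactants: 16 (1R,3R,4S,5S,6R)-3,5-bis[(tert-butyldimethylsilyl)oxy]-4-(1-iodoethenyl)-1-methyl-7-oxabicyclo[4.1.0]heptan-2-one
Product: 17 (2R,3S,4S,5S,6R)-4,6-bis[(tert-butyldimethylsilyl)oxy]-2,3-dihydroxy-5-(1-iodoethenyl)-2-methylcyclohexan-1-one
Conditions: HClO4 (aq., 1 M), THF, 0 °C to rt
Reagents that add atoms: water, O
Why: Acid-catalysed hydrolysis of the α,β-epoxy ketone: water should attack C6 (β to the carbonyl, the α-carbon being deactivated and quaternary) with inversion in a trans-diaxial opening, setting C6–OH cis to C5–O and trans to the retained C1–OH.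

Step 13
Reactants: 18 4-methylpent-3-en-1-ol
Product: 19 4-methylpent-3-enal
Conditions: DMP, CH2Cl2, 0 °C; used at once without purification
Reagents that add atoms: none
Why: Non-basic periodinane oxidation gives the β,γ-unsaturated aldehyde, which is used immediately to avoid migration of the double bond into conjugation.

Step 14
Reactants: 17 (2R,3S,4S,5S,6R)-4,6-bis[(tert-butyldimethylsilyl)oxy]-2,3-dihydroxy-5-(1-iodoethenyl)-2-methylcyclohexan-1-one; 19 4-methylpent-3-enal
Product: 20 (2R,3S,4S,5S,6R)-4,6-bis[(tert-butyldimethylsilyl)oxy]-2,3-dihydroxy-5-[(3S)-3-hydroxy-6-methylhepta-1,5-dien-2-yl]-2-methylcyclohexan-1-one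
Conditions: CrCl2 (4 equiv), (R)-4-isopropyl-2-[2-(methanesulfonamido)-3-methylphenyl]-2-oxazoline, Et3N, THF, rt; then NiCl2 (cat.), 17 and 19, rt
Reagents that add atoms: none
Why: Nozaki–Hiyama–Kishi coupling: nickel inserts into the C–I bond, the vinyl group passes to trivalent chromium and adds to the aldehyde only (ring ketone and free hydroxyls are tolerated), forming C7–C8 with the C8 configuration set by the chiral sulfonamide–oxazoline ligand on chromium.

Step 15
Reactants: 20 (2R,3S,4S,5S,6R)-4,6-bis[(tert-butyldimethylsilyl)oxy]-2,3-dihydroxy-5-[(3S)-3-hydroxy-6-methylhepta-1,5-dien-2-yl]-2-methylcyclohexan-1-one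
Product: 21 (2R,3S,4S,5S,6R)-2,3,4,6-tetrahydroxy-5-[(3S)-3-hydroxy-6-methylhepta-1,5-dien-2-yl]-2-methylcyclohexan-1-one
Conditions: HF·pyridine, pyridine, THF, 0 °C to rt
Reagents that add atoms: none
Why: Buffered acidic fluoride removes both silyl ethers without the basic conditions that would trigger retro-aldol cleavage of the β-hydroxy ketone.

Step 16
Reactants: 21 (2R,3S,4S,5S,6R)-2,3,4,6-tetrahydroxy-5-[(3S)-3-hydroxy-6-methylhepta-1,5-dien-2-yl]-2-methylcyclohexan-1-one
Product: 22 the 4-O,6-O,3′-O-tris[(Z)-2-methylbut-2-enoate] of 21 (ring 2R,3S,4S,5S,6R; side chain 3S; hydroxyls at C2 and C3 of the cyclohexanone free)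
Conditions: angelic acid (3.6 equiv), 2,4,6-trichlorobenzoyl chloride, Et3N, toluene, rt; then 21, 60–70 °C, no DMAP
Reagents that add atoms: angelic acid [(Z)-2-methylbut-2-enoic acid], C/C=C(/C)C(=O)O
Why: Yamaguchi esterification through the preformed mixed anhydride (DMAP-free to keep the Z geometry) should acylate the two equatorial ring hydroxyls (C3, C5) and the allylic C8 hydroxyl, while the axial C6 hydroxyl next to the quaternary C1 and the tertiary C1 hydroxyl are too hindered to react.

Step 17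
Reactants: 22 tris-angelate
Product: 23 CNP0313777.1, the 4-O,6-O,3′-O-tris[(Z)-2-methylbut-2-enoate] of (2R,3S,4S,5S,6R)-5-{(3S)-4-[(2R)-3,3-dimethyloxiran-2-yl]-3-hydroxybut-1-en-2-yl}-2,3,4,6-tetrahydroxy-2-methylcyclohexan-1-one
Conditions: 1,2:4,5-di-O-isopropylidene-β-D-erythro-2,3-hexodiulo-2,6-pyranose (1 equiv), KHSO5 (as Oxone), NaHCO3, aq. Na2EDTA, MeCN, 0 °C (pH about 8)
Reagents that add atoms: potassium peroxymonosulfate, [K+].[O-]S(=O)(=O)OO
Why: Shi epoxidation: the chiral dioxirane should epoxidise only the electron-rich trisubstituted alkene (not the 1,1-disubstituted alkene or the electron-poor angelates), the D-fructose-derived ketone giving the (10R)-epoxide, and the near-neutral buffer spares the esters and the β-hydroxy ketone.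

**Compound list**

1 | 3-(trimethylsilyl)prop-2-ynal | C[Si](C)(C)C#CC=O | starting material
2 | (triphenylphosphoranylidene)acetaldehyde | O=CC=P(c1ccccc1)(c1ccccc1)c1ccccc1 | starting material
3 | (2E)-5-(trimethylsilyl)pent-2-en-4-ynal | C[Si](C)(C)C#C/C=C/C=O | intermediate
4 | tert-butyl 3-oxopentanoate | CCC(=O)CC(=O)OC(C)(C)C | starting material
5 | tert-butyl (3R)-5-oxo-2-propanoyl-3-[(trimethylsilyl)ethynyl]pentanoate (both C2 epimers) | C[Si](C)(C)C#C[C@H](CC=O)C(C(=O)OC(C)(C)C)C(=O)CC | intermediate (not isolated)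
6 | (5R)-2-methyl-5-[(trimethylsilyl)ethynyl]cyclohex-2-en-1-one | C[Si](C)(C)C#C[C@H]1CC(=O)C(C)=CC1 | intermediate
7 | (5R)-5-ethynyl-2-methylcyclohex-2-en-1-one | C#C[C@H]1CC(=O)C(C)=CC1 | intermediate (not isolated)
8 | (5R)-5-(1-iodoethenyl)-2-methylcyclohex-2-en-1-one | C=C(I)[C@H]1CC(=O)C(C)=CC1 | intermediate
9 | (5R,6S)-6-hydroxy-5-(1-iodoethenyl)-2-methylcyclohex-2-en-1-one | C=C(I)[C@H]1[C@H](O)C(=O)C(C)=CC1 | intermediate
10 | (5R,6S)-6-[(tert-butyldimethylsilyl)oxy]-5-(1-iodoethenyl)-2-methylcyclohex-2-en-1-one | C=C(I)[C@H]1[C@H](O[Si](C)(C)C(C)(C)C)C(=O)C(C)=CC1 | intermediate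
11 | (1R,3S,4R,6R)-3-[(tert-butyldimethylsilyl)oxy]-4-(1-iodoethenyl)-1-methyl-7-oxabicyclo[4.1.0]heptan-2-one | C=C(I)[C@H]1[C@H](O[Si](C)(C)C(C)(C)C)C(=O)[C@]2(C)O[C@@H]2C1 | intermediate
12 | (1R,4R,5R)-4-[(tert-butyldimethylsilyl)oxy]-5-(1-iodoethenyl)-2-methylcyclohex-2-en-1-ol | C=C(I)[C@H]1[C@H](O[Si](C)(C)C(C)(C)C)C=C(C)[C@H](O)C1 | intermediate
13 | (4R,5R)-4-[(tert-butyldimethylsilyl)oxy]-5-(1-iodoethenyl)-2-methylcyclohex-2-en-1-one | C=C(I)[C@H]1[C@H](O[Si](C)(C)C(C)(C)C)C=C(C)C(=O)C1 | intermediate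
14 | (4R,5R,6R)-4-[(tert-butyldimethylsilyl)oxy]-6-hydroxy-5-(1-iodoethenyl)-2-methylcyclohex-2-en-1-one | C=C(I)[C@H]1[C@H](O[Si](C)(C)C(C)(C)C)C=C(C)C(=O)[C@@H]1O | intermediate
15 | (4R,5S,6R)-4,6-bis[(tert-butyldimethylsilyl)oxy]-5-(1-iodoethenyl)-2-methylcyclohex-2-en-1-one | C=C(I)[C@H]1[C@H](O[Si](C)(C)C(C)(C)C)C=C(C)C(=O)[C@@H]1O[Si](C)(C)C(C)(C)C | intermediate
16 | (1R,3R,4S,5S,6R)-3,5-bis[(tert-butyldimethylsilyl)oxy]-4-(1-iodoethenyl)-1-methyl-7-oxabicyclo[4.1.0]heptan-2-one | C=C(I)[C@H]1[C@H](O[Si](C)(C)C(C)(C)C)[C@H]2O[C@@]2(C)C(=O)[C@@H]1O[Si](C)(C)C(C)(C)C | intermediate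
17 | (2R,3S,4S,5S,6R)-4,6-bis[(tert-butyldimethylsilyl)oxy]-2,3-dihydroxy-5-(1-iodoethenyl)-2-methylcyclohexan-1-one | C=C(I)[C@H]1[C@H](O[Si](C)(C)C(C)(C)C)[C@H](O)[C@@](C)(O)C(=O)[C@@H]1O[Si](C)(C)C(C)(C)C | intermediate
18 | 4-methylpent-3-en-1-ol | CC(C)=CCCO | starting material
19 | 4-methylpent-3-enal | CC(C)=CCC=O | intermediate
20 | (2R,3S,4S,5S,6R)-4,6-bis[(tert-butyldimethylsilyl)oxy]-2,3-dihydroxy-5-[(3S)-3-hydroxy-6-methylhepta-1,5-dien-2-yl]-2-methylcyclohexan-1-one | C=C([C@H]1[C@H](O[Si](C)(C)C(C)(C)C)[C@H](O)[C@@](C)(O)C(=O)[C@@H]1O[Si](C)(C)C(C)(C)C)[C@H](CC=C(C)C)O | intermediate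
21 | (2R,3S,4S,5S,6R)-2,3,4,6-tetrahydroxy-5-[(3S)-3-hydroxy-6-methylhepta-1,5-dien-2-yl]-2-methylcyclohexan-1-one | C=C([C@H]1[C@H](O)[C@H](O)[C@@](C)(O)C(=O)[C@@H]1O)[C@H](CC=C(C)C)O | intermediate
22 | 4-O,6-O,3′-O-tris[(Z)-2-methylbut-2-enoate] of 21 | C=C([C@H]1[C@H](OC(=O)/C(C)=C\C)[C@H](O)[C@@](C)(O)C(=O)[C@@H]1OC(=O)/C(C)=C\C)[C@H](CC=C(C)C)OC(=O)/C(C)=C\C | intermediate
23 | CNP0313777.1 | C=C([C@H]1[C@H](OC(=O)/C(C)=C\C)[C@H](O)[C@@](C)(O)C(=O)[C@@H]1OC(=O)/C(C)=C\C)[C@H](C[C@H]1OC1(C)C)OC(=O)/C(C)=C\C | target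

**Step count**

Total steps: 17. Longest linear sequence: 16 (steps 1–12 and 14–17; step 13 prepares the aldehyde partner).

**Steps most likely to fail, with fallbacks**

Step 16. The triple esterification may stall at the hindered C5 hydroxyl, run on to the C6 hydroxyl, or be accompanied by acyl migration or Z-to-E isomerisation. The fallback sets out from 21 and esterifies in two stages. The cis C5/C6 diol is first tied up with 2-methoxypropene and PPTS as acetonide F1. The C3 and C8 hydroxyls are then acylated with the same mixed anhydride to give bis-angelate acetonide F2. Aqueous AcOH frees the diol to give bis-angelate diol F3. The dibutylstannylene acetal (Bu2SnO, toluene) then directs the last angeloylation to the equatorial C5 oxygen, and the route is rejoined at 22.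

Step 11. Facial selectivity may be eroded because the C4 side chain and the C5 silyloxy group bias the two faces in opposite senses, which would give the wrong C1/C6 diol after hydrolysis. The fallback sets out from 15 and uses hydroxyl direction instead. Luche reduction (NaBH4, CeCl3·7H2O, MeOH) should give the equatorial C2 carbinol on the face of the C4 side chain, allylic alcohol F4. VO(acac)2 with tert-butyl hydroperoxide then delivers oxygen syn to that hydroxyl and anti to the C5 silyloxy group, giving epoxy alcohol F5. DMP oxidation rejoins the route at 16.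

Step 14. Diastereoselection at C8 may be low if the ligand is mismatched with the substrate or the free hydroxyls compete for chromium. The fallback sets out from 17 and 19, coupled with CrCl2 and NiCl2 (cat.) without the chiral ligand, which gives 20 together with its C8 epimer F6. MnO2 oxidises only the allylic C8 carbinol of the mixture to enone F7. Corey–Bakshi–Shibata reduction with the (R)-configured B-methyl oxazaborolidine and catecholborane (reagent control, alkenyl group as the large substituent, hindered ring ketone untouched) rejoins the route at 20.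

**Further compounds**

F1 | step 16 | 4,3-O-isopropylidene acetal (C5/C6 acetonide, target numbering) of 21 | C=C([C@H]1[C@@H]2OC(C)(C)O[C@@H]2[C@@](C)(O)C(=O)[C@@H]1O)[C@H](CC=C(C)C)O
F2 | step 16 | C3,C8-bis-angelate of acetonide F1 | C=C([C@H]1[C@@H]2OC(C)(C)O[C@@H]2[C@@](C)(O)C(=O)[C@@H]1OC(=O)/C(C)=C\C)[C@H](CC=C(C)C)OC(=O)/C(C)=C\C
F3 | step 16 | C3,C8-bis-angelate with free C5/C6 diol | C=C([C@H]1[C@H](O)[C@H](O)[C@@](C)(O)C(=O)[C@@H]1OC(=O)/C(C)=C\C)[C@H](CC=C(C)C)OC(=O)/C(C)=C\C
F4 | step 11 | 4,6-bis[(tert-butyldimethylsilyl)oxy]-5-(1-iodoethenyl)-2-methylcyclohex-2-en-1-ol (hydroxyl cis to the iodoethenyl group) | C=C(I)[C@H]1[C@H](O[Si](C)(C)C(C)(C)C)C=C(C)[C@@H](O)[C@@H]1O[Si](C)(C)C(C)(C)C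
F5 | step 11 | 3,5-bis[(tert-butyldimethylsilyl)oxy]-4-(1-iodoethenyl)-1-methyl-7-oxabicyclo[4.1.0]heptan-2-ol (epoxide syn to the hydroxyl) | C=C(I)[C@H]1[C@H](O[Si](C)(C)C(C)(C)C)[C@H]2O[C@@]2(C)[C@@H](O)[C@@H]1O[Si](C)(C)C(C)(C)C
F6 | step 14 | C8 epimer of 20 [(3R)-3-hydroxy-6-methylhepta-1,5-dien-2-yl side chain] | C=C([C@H]1[C@H](O[Si](C)(C)C(C)(C)C)[C@H](O)[C@@](C)(O)C(=O)[C@@H]1O[Si](C)(C)C(C)(C)C)[C@@H](CC=C(C)C)O
F7 | step 14 | (2R,3S,4S,5S,6R)-4,6-bis[(tert-butyldimethylsilyl)oxy]-2,3-dihydroxy-2-methyl-5-(6-methyl-3-oxohepta-1,5-dien-2-yl)cyclohexan-1-one | C=C([C@H]1[C@H](O[Si](C)(C)C(C)(C)C)[C@H](O)[C@@](C)(O)C(=O)[C@@H]1O[Si](C)(C)C(C)(C)C)C(=O)CC=C(C)C
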